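**Plan**

1. Cuts, in retrosynthetic order: the six O–Me bonds; the stilbene C=C (Horner–Wadsworth–Emmons) back to a C5 aldehyde; O1–C7a (SNAr on a fluoride para to that formyl group); then C3–C3a and C2–aryl (catechol ring) in one operation, with C2–O first traced back to C2–B.
2. Enabling feature: C2 and C3 of the dihydrofuran ring are the two carbons of a former (E)-alkene that already bears the resorcinol ring on C3. C3 lacks only ring A (the benzo ring), and C2 lacks only the catechol ring and an oxygen, whose place boron can hold.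
3. Forward: ring A is made as an ortho-fluoro aryl triflate with the C5 formyl group masked as a dioxolane. The alkene enters as the (E)-styryl boronic ester of cis-1,2-dimethylacenaphthene-1,2-diol (B(mac)), chosen over the pinacol ester because β-substituted alkenyl pinacol boronates tend to give plain Suzuki coupling.
4. One three-component coupling joins the chain; then C–B becomes C–OH, the acetal is removed, the only ring made in the route (the dihydrofuran, O1–C7a) is closed, the styryl arm is added and the methyl ethers are removed.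
5. Stereochemistry: anti addition of the two aryl groups across the (E)-alkene gives the relative configuration (trans C2/C3), and the chiral ferrocenyl diphosphine on palladium gives the absolute one (2S,3S). The oxidation is retentive and the ring closes at an aromatic carbon, so neither centre is touched again.

Key step: step 5

Assumption: the ligand is written as its (Rp,Rp) antipode by analogy with simpler alkenylboron ate complexes; if it should direct palladium to the Re face of the β-carbon, the (Sp,Sp) antipode is used and nothing else changes.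

**Route**

Step 1
Reactants: 1 4-fluoro-3-hydroxybenzaldehyde
Product: 2 2-fluoro-5-formylphenyl trifluoromethanesulfonate
Conditions: Tf2O, pyridine, CH2Cl2, 0 °C
Reagents that add atoms: trifluoromethanesulfonic anhydride, O=S(=O)(OS(=O)(=O)C(F)(F)F)C(F)(F)F
Why: O-triflation of the phenol with triflic anhydride and pyridine as acid scavenger is fast at 0 °C and leaves the formyl group and the aryl fluoride untouched.

Step 2
Reactants: 2 2-fluoro-5-formylphenyl trifluoromethanesulfonate
Product: 3 5-(1,3-dioxolan-2-yl)-2-fluorophenyl trifluoromethanesulfonate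
Conditions: ethylene glycol, p-TsOH·H2O (cat.), toluene, reflux, Dean–Stark trap
Reagents that add atoms: ethane-1,2-diol, OCCO
Why: Acid-catalysed acetalisation driven by azeotropic removal of water; the dioxolane hides the formyl group from the organolithium-derived borate of step 5, and aryl triflate and aryl fluoride are stable to anhydrous acid.

Step 3
Reactants: 4 acenaphthylene-1,2-dione
Product: 5 (1R,2S)-1,2-dimethyl-1,2-dihydroacenaphthylene-1,2-diol (cis, meso)
Conditions: AlMe3, toluene, 0 °C → rt; aq. HCl work-up; recrystallisation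
Reagents that add atoms: trimethylaluminium, C[Al](C)C
Why: Double 1,2-addition of methyl to the 1,2-diketone, in which the second methyl group should enter anti to the bulky aluminium alkoxide formed first, so that the cis diol, the only isomer able to span one boron atom, predominates and is purified by crystallisation.

Step 4
Reactants: 6 1-ethynyl-3,5-dimethoxybenzene; 5 (1R,2S)-1,2-dimethyl-1,2-dihydroacenaphthylene-1,2-diol
Product: 8 the (E)-styryl B(mac) ester 8-[(E)-2-(3,5-dimethoxyphenyl)ethenyl]-6b,9a-dimethyl-6b,9a-dihydroacenaphtho[1,2-d][1,3,2]dioxaborole (cis-fused), via catechol alkenylboronate 7 (not isolated)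
Conditions: catecholborane, THF, 70 °C; then 5, rt
Reagents that add atoms: catecholborane, B1Oc2ccccc2O1
Why: Syn, anti-Markovnikov hydroboration of the terminal arylalkyne puts boron on the terminal carbon and gives the (E)-alkenylboronate, whose labile catechol ester then exchanges with the more basic, rigidly cis ditertiary diol 5 (transesterification); this fixes the alkene geometry that step 5 translates into the C2/C3 relationship.

Step 5
Reactants: 9 4-bromo-1,2-dimethoxybenzene; 8 the (E)-styryl B(mac) ester; 3 5-(1,3-dioxolan-2-yl)-2-fluorophenyl trifluoromethanesulfonate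
Product: 12 8-[(1S,2S)-2-[5-(1,3-dioxolan-2-yl)-2-fluorophenyl]-1-(3,4-dimethoxyphenyl)-2-(3,5-dimethoxyphenyl)ethyl]-6b,9a-dimethyl-6b,9a-dihydroacenaphtho[1,2-d][1,3,2]dioxaborole (cis-fused B(mac) ester), via (3,4-dimethoxyphenyl)lithium 10 (not isolated), via lithium alkenyl(aryl)borate 11 (not isolated)
Conditions: 9, t-BuLi (2 equiv), THF, −78 °C; then 8, −78 °C → rt; then 3, Pd(OAc)2 (cat.), (Rp,Rp)-1,1′-bis[bis(4-methoxy-3,5-dimethylphenyl)phosphino]-2,2′-bis[(S)-α-(dimethylamino)benzyl]ferrocene (MandyPhos type, cat.), KOTf, THF, 60 °C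
Reagents that add atoms: none
Why: Bromine–lithium exchange gives aryllithium 10, which adds to the trigonal boron of 8 to form the four-coordinate borate 11; oxidative addition of triflate 3 to zerovalent palladium gives a cationic aryl complex of divalent palladium that binds the alkene of 11 and induces a 1,2-metallate shift in which the 3,4-dimethoxyphenyl group moves from boron to the boron-bearing carbon (future C2) anti to palladium, and the benzylic alkylpalladium so formed (future C3) reductively eliminates with ring A, creating C2–aryl and C3–C3a. The closest known reaction type is the palladium-catalysed enantioselective conjunctive cross-coupling of β-substituted alkenyl B(mac) ate complexes with aryl triflates; no ring is closed in this step. Relative configuration: the anti-periplanar shift followed by stereoretentive reductive elimination amounts to anti addition of the two aryl groups across the (E)-alkene and can only give the (1S,2S)/(1R,2R) pair, the one that maps onto the trans ring. Absolute configuration: both centres are fixed together by the chiral ferrocenyl diphosphine, which must hold palladium on the Si face of the β-carbon so that ring A enters there and the migrating aryl group enters C2 from the opposite face. The step needs the metallate shift to outrun direct Suzuki-type transfer of the alkenyl or aryl group: the shielded oxygen atoms of the mac diol disfavour transmetalation, the triflate leaves palladium cationic and alkene-seeking, and KOTf precipitates the bromide left by the exchange. The aryl fluoride and the dioxolane of 3 are inert to the borate and to palladium, and the oxygen for which boron stands is delivered in step 6.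

Step 6
Reactants: 12 the (1S,2S) benzylic B(mac) ester
Product: 13 (1S,2S)-2-[5-(1,3-dioxolan-2-yl)-2-fluorophenyl]-1-(3,4-dimethoxyphenyl)-2-(3,5-dimethoxyphenyl)ethan-1-ol
Conditions: 3 M NaOH, 30% H2O2, THF, 0 °C → rt
Reagents that add atoms: hydrogen peroxide, OO
Why: Alkaline peroxide oxidation of the boronic ester, in which hydroperoxide adds to boron and the benzylic carbon migrates from boron to oxygen with retention, so the C2 configuration set in step 5 is carried into the alcohol; dioxolane, aryl fluoride and methyl ethers are inert to these conditions.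

Step 7
Reactants: 13 (1S,2S)-2-[5-(1,3-dioxolan-2-yl)-2-fluorophenyl]-1-(3,4-dimethoxyphenyl)-2-(3,5-dimethoxyphenyl)ethan-1-ol
Product: 14 3-[(1S,2S)-2-(3,4-dimethoxyphenyl)-1-(3,5-dimethoxyphenyl)-2-hydroxyethyl]-4-fluorobenzaldehyde
Conditions: 1 M HCl, THF, rt
Reagents that add atoms: water, O
Why: Acid-catalysed hydrolysis of the aryl dioxolane through an aryl-stabilised oxocarbenium ion should be far faster in dilute aqueous acid at room temperature than ionisation of the hindered para-alkoxybenzylic carbinol, so the formyl group is freed without touching either stereocentre.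

Step 8
Reactants: 14 3-[(1S,2S)-2-(3,4-dimethoxyphenyl)-1-(3,5-dimethoxyphenyl)-2-hydroxyethyl]-4-fluorobenzaldehyde
Product: 15 (2S,3S)-2-(3,4-dimethoxyphenyl)-3-(3,5-dimethoxyphenyl)-2,3-dihydro-1-benzofuran-5-carbaldehyde
Conditions: Cs2CO3, DMF, 60 °C, high dilution
Reagents that add atoms: none
Why: Intramolecular nucleophilic aromatic substitution (addition–elimination through a Meisenheimer intermediate stabilised by the para-formyl group), in which the C2 alkoxide attacks the fluorine-bearing carbon in a 5-exo closure of O1–C7a; the new bond is made at an aromatic carbon, so both stereocentres are retained and the (1S,2S) alcohol gives the trans-(2S,3S) ring.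

Step 9
Reactants: 15 (2S,3S)-2-(3,4-dimethoxyphenyl)-3-(3,5-dimethoxyphenyl)-2,3-dihydro-1-benzofuran-5-carbaldehyde; 16 diethyl [(3,5-dimethoxyphenyl)methyl]phosphonate
Product: 17 (2S,3S)-2-(3,4-dimethoxyphenyl)-3-(3,5-dimethoxyphenyl)-5-[(E)-2-(3,5-dimethoxyphenyl)ethenyl]-2,3-dihydro-1-benzofuran
Conditions: 16, KOt-Bu, THF, 0 °C; then 15, 0 °C → rt
Reagents that add atoms: none
Why: Horner–Wadsworth–Emmons olefination of the aryl aldehyde with the benzylic phosphonate anion gives the (E)-stilbene through the thermodynamically controlled anti pathway, and the pre-formed phosphonate anion is too weak a base to remove the C3 hydrogen.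

Step 10
Reactants: 17 (2S,3S)-2-(3,4-dimethoxyphenyl)-3-(3,5-dimethoxyphenyl)-5-[(E)-2-(3,5-dimethoxyphenyl)ethenyl]-2,3-dihydro-1-benzofuran
Product: 18 5-[(E)-2-[(2S,3S)-2-(3,4-dihydroxyphenyl)-3-(3,5-dihydroxyphenyl)-2,3-dihydro-1-benzofuran-5-yl]ethenyl]benzene-1,3-diol (CNP0207985.1)
Conditions: BCl3, n-Bu4NI, CH2Cl2, −78 °C → rt; then ice-water
Reagents that add atoms: none
Why: Lewis-acid-assisted SN2 ether cleavage, in which BCl3 coordinates each methoxy oxygen and iodide removes the methyl group as iodomethane under conditions mild enough for an (E)-stilbene; should the C2–O1 bond open reversibly, it should re-close to the more stable trans ring because C3 is not affected.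

**Compound list**

1 | 4-fluoro-3-hydroxybenzaldehyde | O=Cc1ccc(F)c(O)c1 | starting material
2 | 2-fluoro-5-formylphenyl trifluoromethanesulfonate | O=Cc1ccc(F)c(OS(=O)(=O)C(F)(F)F)c1 | intermediate
3 | 5-(1,3-dioxolan-2-yl)-2-fluorophenyl trifluoromethanesulfonate | O=S(=O)(Oc1cc(C2OCCO2)ccc1F)C(F)(F)F | intermediate
4 | acenaphthylene-1,2-dione (acenaphthoquinone) | O=C1C(=O)c2cccc3cccc1c23 | starting material
5 | (1R,2S)-1,2-dimethyl-1,2-dihydroacenaphthylene-1,2-diol (cis, meso; the mac diol) | C[C@]1(O)c2cccc3cccc(c23)[C@@]1(C)O | intermediate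
6 | 1-ethynyl-3,5-dimethoxybenzene | C#Cc1cc(OC)cc(OC)c1 | starting material
7 | 2-[(E)-2-(3,5-dimethoxyphenyl)ethenyl]-1,3,2-benzodioxaborole (formed in the flask) | COc1cc(OC)cc(/C=C/B2Oc3ccccc3O2)c1 | intermediate
8 | 8-[(E)-2-(3,5-dimethoxyphenyl)ethenyl]-6b,9a-dimethyl-6b,9a-dihydroacenaphtho[1,2-d][1,3,2]dioxaborole (cis-fused; (E)-styryl B(mac) ester) | COc1cc(OC)cc(/C=C/B2O[C@]3(C)c4cccc5cccc(c45)[C@]3(C)O2)c1 | intermediate
9 | 4-bromo-1,2-dimethoxybenzene | COc1ccc(Br)cc1OC | starting material
10 | (3,4-dimethoxyphenyl)lithium (formed in the flask) | [Li]c1ccc(OC)c(OC)c1 | intermediate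
11 | lithium 8-[(E)-2-(3,5-dimethoxyphenyl)ethenyl]-8-(3,4-dimethoxyphenyl)-6b,9a-dimethyl-6b,9a-dihydroacenaphtho[1,2-d][1,3,2]dioxaborol-8-uide (formed in the flask; configuration at boron without consequence) | [Li+].COc1cc(OC)cc(/C=C/[B-]2(c3ccc(OC)c(OC)c3)O[C@]3(C)c4cccc5cccc(c45)[C@]3(C)O2)c1 | intermediate
12 | 8-[(1S,2S)-2-[5-(1,3-dioxolan-2-yl)-2-fluorophenyl]-1-(3,4-dimethoxyphenyl)-2-(3,5-dimethoxyphenyl)ethyl]-6b,9a-dimethyl-6b,9a-dihydroacenaphtho[1,2-d][1,3,2]dioxaborole (cis-fused B(mac) ester) | Fc1ccc(C2OCCO2)cc1[C@H](c1cc(OC)cc(OC)c1)[C@@H](c1ccc(OC)c(OC)c1)B1O[C@]2(C)c3cccc4cccc(c34)[C@]2(C)O1 | intermediate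
13 | (1S,2S)-2-[5-(1,3-dioxolan-2-yl)-2-fluorophenyl]-1-(3,4-dimethoxyphenyl)-2-(3,5-dimethoxyphenyl)ethan-1-ol | Fc1ccc(C2OCCO2)cc1[C@H](c1cc(OC)cc(OC)c1)[C@@H](c1ccc(OC)c(OC)c1)O | intermediate
14 | 3-[(1S,2S)-2-(3,4-dimethoxyphenyl)-1-(3,5-dimethoxyphenyl)-2-hydroxyethyl]-4-fluorobenzaldehyde | Fc1ccc(C=O)cc1[C@H](c1cc(OC)cc(OC)c1)[C@@H](c1ccc(OC)c(OC)c1)O | intermediate
15 | (2S,3S)-2-(3,4-dimethoxyphenyl)-3-(3,5-dimethoxyphenyl)-2,3-dihydro-1-benzofuran-5-carbaldehyde | O=Cc1ccc2c(c1)[C@H](c1cc(OC)cc(OC)c1)[C@@H](c1ccc(OC)c(OC)c1)O2 | intermediate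
16 | diethyl [(3,5-dimethoxyphenyl)methyl]phosphonate | CCOP(=O)(Cc1cc(OC)cc(OC)c1)OCC | starting material
17 | (2S,3S)-2-(3,4-dimethoxyphenyl)-3-(3,5-dimethoxyphenyl)-5-[(E)-2-(3,5-dimethoxyphenyl)ethenyl]-2,3-dihydro-1-benzofuran | COc1cc(OC)cc(/C=C/c2ccc3c(c2)[C@H](c2cc(OC)cc(OC)c2)[C@@H](c2ccc(OC)c(OC)c2)O3)c1 | intermediate
18 | 5-[(E)-2-[(2S,3S)-2-(3,4-dihydroxyphenyl)-3-(3,5-dihydroxyphenyl)-2,3-dihydro-1-benzofuran-5-yl]ethenyl]benzene-1,3-diol | Oc1cc(O)cc(/C=C/c2ccc3c(c2)[C@H](c2cc(O)cc(O)c2)[C@@H](c2ccc(O)c(O)c2)O3)c1 | target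

**Step count and risks**

Total steps: 10. Longest linear sequence: 8 steps (steps 1, 2, 5, 6, 7, 8, 9, 10; the branch through steps 3 and 4 is equally long).

Steps most likely to fail:

1. Step 5. A β-aryl alkenylboronate combined with an ortho-substituted aryl triflate lies outside the tested range of this coupling. The anti relationship is secured by the mechanism, but the palladium–diphosphine complex may discriminate the two faces of the flat, conjugated alkene poorly, so that the product has the right relative but insufficient absolute purity. Fallback: classical resolution replaces catalyst control. It sets out from alcohol 13 (scalemic, after steps 5 and 6) and comes back at 13. Alcohol 13 is acylated with (S)-naproxen (DCC, DMAP, CH2Cl2). Because only one relative configuration is present, just two esters arise: (1S,2S)-2-[5-(1,3-dioxolan-2-yl)-2-fluorophenyl]-1-(3,4-dimethoxyphenyl)-2-(3,5-dimethoxyphenyl)ethyl (2S)-2-(6-methoxynaphthalen-2-yl)propanoate F1 and its diastereomer (1R,2R)-2-[5-(1,3-dioxolan-2-yl)-2-fluorophenyl]-1-(3,4-dimethoxyphenyl)-2-(3,5-dimethoxyphenyl)ethyl (2S)-2-(6-methoxynaphthalen-2-yl)propanoate F2. They are separated by crystallisation or chromatography, and F1 is cleaved with LiOH in aqueous THF/MeOH to return enantiopure 13.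

2. Step 10. Lewis-acid activation of O1 can ionise the C2–O1 bond, because the para oxygen of the catechol ring stabilises a C2 cation. That cation, or the protonated stilbene, can then be captured by the electron-rich arenes, which leads to ring opening and oligomerisation instead of clean ether cleavage. Fallback: the ether cleavage is moved to a stage without the stilbene and with O1 deactivated by the para-formyl group, and the synthesis is finished with fluoride-labile groups. It sets out from aldehyde 15 and comes back at 18. BCl3/n-Bu4NI on 15 gives (2S,3S)-2-(3,4-dihydroxyphenyl)-3-(3,5-dihydroxyphenyl)-2,3-dihydro-1-benzofuran-5-carbaldehyde F3. TBSCl and imidazole in DMF give (2S,3S)-2-[3,4-bis(tert-butyldimethylsilyloxy)phenyl]-3-[3,5-bis(tert-butyldimethylsilyloxy)phenyl]-2,3-dihydro-1-benzofuran-5-carbaldehyde F4. Horner–Wadsworth–Emmons reaction (NaH, THF) with diethyl {[3,5-bis(tert-butyldimethylsilyloxy)phenyl]methyl}phosphonate F5, obtained by Arbuzov reaction of the known 3,5-bis(tert-butyldimethylsilyloxy)benzyl bromide with triethyl phosphite, gives the hexakis(tert-butyldimethylsilyl) ether of the target F6. Et3N·3HF in THF then removes the silyl groups to give 18.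

3. Step 8. The secondary benzylic alkoxide is generated beside a free formyl group, so intermolecular hydride transfer from the alkoxide to the aldehyde (Meerwein–Ponndorf or Cannizzaro type) may compete with ring closure. Fallback: the ring is closed while the aldehyde is still masked. It sets out from 13 and comes back at 15. KOt-Bu in THF/DMPU at 60 °C closes O1–C7a by intramolecular SNAr of the potassium alkoxide on the non-activated fluoroarene, giving (2S,3S)-2-(3,4-dimethoxyphenyl)-3-(3,5-dimethoxyphenyl)-5-(1,3-dioxolan-2-yl)-2,3-dihydro-1-benzofuran F7. 1 M HCl in THF then frees the aldehyde 15.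

**Further compounds**

F1 | step 5 | (1S,2S)-2-[5-(1,3-dioxolan-2-yl)-2-fluorophenyl]-1-(3,4-dimethoxyphenyl)-2-(3,5-dimethoxyphenyl)ethyl (2S)-2-(6-methoxynaphthalen-2-yl)propanoate | Fc1ccc(C2OCCO2)cc1[C@H](c1cc(OC)cc(OC)c1)[C@@H](c1ccc(OC)c(OC)c1)OC(=O)[C@@H](C)c1ccc2cc(OC)ccc2c1
F2 | step 5 | (1R,2R)-2-[5-(1,3-dioxolan-2-yl)-2-fluorophenyl]-1-(3,4-dimethoxyphenyl)-2-(3,5-dimethoxyphenyl)ethyl (2S)-2-(6-methoxynaphthalen-2-yl)propanoate | Fc1ccc(C2OCCO2)cc1[C@@H](c1cc(OC)cc(OC)c1)[C@H](c1ccc(OC)c(OC)c1)OC(=O)[C@@H](C)c1ccc2cc(OC)ccc2c1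
F3 | step 10 | (2S,3S)-2-(3,4-dihydroxyphenyl)-3-(3,5-dihydroxyphenyl)-2,3-dihydro-1-benzofuran-5-carbaldehyde | O=Cc1ccc2c(c1)[C@H](c1cc(O)cc(O)c1)[C@@H](c1ccc(O)c(O)c1)O2
F4 | step 10 | (2S,3S)-2-[3,4-bis(tert-butyldimethylsilyloxy)phenyl]-3-[3,5-bis(tert-butyldimethylsilyloxy)phenyl]-2,3-dihydro-1-benzofuran-5-carbaldehyde | O=Cc1ccc2c(c1)[C@H](c1cc(O[Si](C)(C)C(C)(C)C)cc(O[Si](C)(C)C(C)(C)C)c1)[C@@H](c1ccc(O[Si](C)(C)C(C)(C)C)c(O[Si](C)(C)C(C)(C)C)c1)O2
F5 | step 10 | diethyl {[3,5-bis(tert-butyldimethylsilyloxy)phenyl]methyl}phosphonate | CCOP(=O)(Cc1cc(O[Si](C)(C)C(C)(C)C)cc(O[Si](C)(C)C(C)(C)C)c1)OCC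
F6 | step 10 | (2S,3S)-2-[3,4-bis(tert-butyldimethylsilyloxy)phenyl]-3-[3,5-bis(tert-butyldimethylsilyloxy)phenyl]-5-[(E)-2-[3,5-bis(tert-butyldimethylsilyloxy)phenyl]ethenyl]-2,3-dihydro-1-benzofuran | CC(C)(C)[Si](C)(C)Oc1cc(O[Si](C)(C)C(C)(C)C)cc(/C=C/c2ccc3c(c2)[C@H](c2cc(O[Si](C)(C)C(C)(C)C)cc(O[Si](C)(C)C(C)(C)C)c2)[C@@H](c2ccc(O[Si](C)(C)C(C)(C)C)c(O[Si](C)(C)C(C)(C)C)c2)O3)c1
F7 | step 8 | (2S,3S)-2-(3,4-dimethoxyphenyl)-3-(3,5-dimethoxyphenyl)-5-(1,3-dioxolan-2-yl)-2,3-dihydro-1-benzofuran | O1CCOC1c1ccc2c(c1)[C@H](c1cc(OC)cc(OC)c1)[C@@H](c1ccc(OC)c(OC)c1)O2
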